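The C8 side chain of the coumarin, Ar–C(=O)–C(O‑senecioyl)=CMe2, is an α‑acyloxy enone. It is therefore the oxidised, acyl‑shifted isomer of an aryl alkyne carrying a tertiary propargylic ester, Ar–C≡C–CMe2–O‑senecioyl, and the route rests on this relationship. One gold(I)/N‑oxide operation places the ketone oxygen on the alkyne carbon bound to C8 of the benzopyranone. It also moves the senecioyloxy group from the CMe2 carbon to the adjacent alkyne carbon and creates the tetrasubstituted alkene. The precursor is 7‑methoxycoumarin bearing the complete C5 chain and ester at C8. It is assembled by Sonogashira coupling of 8‑iodo‑7‑methoxycoumarin with the preformed propargyl senecioate, and the coumarin bicycle is bought.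

Key step: step 5

Remark on the chemistry: the target has no stereocentre and no alkene with E/Z geometry (each C=C ends in a CMe2 group). It is achiral, so the "single enantiomer" is the compound itself and no stereocontrol is needed.

Step 1
Reactants: 1 umbelliferone (7‑hydroxycoumarin)
Product: 2 7‑hydroxy‑8‑iodocoumarin
Conditions: I2 (1.0 equiv), KI, H2O, added slowly to 1 in 25% aq. NH3, 0 °C to rt; acidic work‑up (slow addition so that free iodine never builds up in the ammonia)
Reagents that add atoms: iodine, II
Why: Electrophilic aromatic iodination of the phenoxide, in which C8 lies ortho to both the 7‑oxido group and the ring oxygen O1 and is the most nucleophilic ring carbon, while one equivalent of iodine holds back di‑iodination and the lactone tolerates the cold dilute ammonia.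

Step 2
Reactants: 2 7‑hydroxy‑8‑iodocoumarin
Product: 3 8‑iodo‑7‑methoxycoumarin
Conditions: MeI (1.5 equiv), K2CO3 (2 equiv), acetone, reflux
Reagents that add atoms: methyl iodide, CI
Why: Williamson ether synthesis (SN2 of the phenoxide on MeI), in which the weak carbonate base leaves the lactone and the aryl iodide untouched.

Step 3
Reactants: 4 2‑methylbut‑3‑yn‑2‑ol; 5 3‑methylbut‑2‑enoyl chloride (senecioyl chloride)
Product: 7 2‑methylbut‑3‑yn‑2‑yl 3‑methylbut‑2‑enoate, via lithium 2‑methylbut‑3‑yn‑2‑olate 6 (not isolated)
Conditions: n‑BuLi (0.98 equiv), THF, −78 °C, 20 min; then 5 (1.05 equiv), −78 to 0 °C; careful concentration (volatile ester)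
Reagents that add atoms: n‑butyllithium, [Li]CCCC (supplies only the lithium of intermediate 6)
Why: O‑acylation of a preformed lithium alkoxide by an acid chloride (addition–elimination), the usual way to esterify tertiary propargylic alkoxides, in which a slight deficit of n‑BuLi removes only the O–H and not the alkyne C–H, and the lack of any amine together with the low temperature keeps the acid chloride off the vinylketene path that leads to the β,γ‑unsaturated ester.

Step 4
Reactants: 3 8‑iodo‑7‑methoxycoumarin; 7 2‑methylbut‑3‑yn‑2‑yl 3‑methylbut‑2‑enoate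
Product: 8 4‑(7‑methoxy‑2‑oxo‑2H‑chromen‑8‑yl)‑2‑methylbut‑3‑yn‑2‑yl 3‑methylbut‑2‑enoate (7‑methoxycoumarin with C≡C–CMe2–O‑senecioyl at C8)
Conditions: PdCl2(PPh3)2 (4 mol %), CuI (4 mol %), Et3N (3 equiv), degassed THF, 7 (1.3 equiv, added slowly), rt to 45 °C
Reagents that add atoms: none
Why: Sonogashira coupling of an aryl iodide with a terminal alkyne, in which the C–I bond adds to Pd(0) readily despite its two ortho oxygen substituents, a plain carboxylate is too poor a leaving group for Pd(0) to ionise the propargylic ester at this temperature, and a tertiary amine as sole base excludes both lactone aminolysis and copper‑mediated propargylic amination.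

Step 5
Reactants: 8 4‑(7‑methoxy‑2‑oxo‑2H‑chromen‑8‑yl)‑2‑methylbut‑3‑yn‑2‑yl 3‑methylbut‑2‑enoate; 9 8‑methylquinoline N‑oxide
Product: 10 kimcuongin, 1‑(7‑methoxy‑2‑oxo‑2H‑chromen‑8‑yl)‑3‑methyl‑1‑oxobut‑2‑en‑2‑yl 3‑methylbut‑2‑enoate
Conditions: IPrAuNTf2 (5 mol %; IPr = 1,3‑bis(2,6‑diisopropylphenyl)imidazol‑2‑ylidene), 9 (1.2 equiv, dried, present from the start), 4 Å MS, dry 1,2‑dichloroethane, rt
Reagents that add atoms: 8‑methylquinoline N‑oxide 9 (oxygen donor, already listed as reactant), Cc1cccc2ccc[n+]([O-])c12
Why: IPrAu+ coordinates the C≡C bond of 8, the N‑oxide oxygen of 9 adds anti to gold at the alkyne carbon bonded to coumarin C8, and N–O heterolysis releases 8‑methylquinoline and leaves an α‑oxo gold carbene on the carbon next to the quaternary O–CMe2 centre. The senecioate carbonyl oxygen then bonds to this carbene carbon to give a fleeting five‑membered 1,3‑dioxolan‑2‑ylium, which breaks its tertiary C–O bond while gold leaves, so that the aryl ketone, the enol‑ester C–O bond and the C=CMe2 alkene all appear in one operation (the former C=O oxygen becomes the enol oxygen); a 1,2‑acyloxy shift first and oxygen transfer to the resulting vinyl gold carbene second would end at the same compound. The reaction type is the known gold(I)/N‑oxide oxidation of internal propargylic carboxylates to α‑acyloxy enones, a close relative of the sulfoxide oxidation of gold carbenes made by 1,2‑acyloxy migration. No ring remains closed and no stereocentre or E/Z element is created, because the new alkene ends in two methyl groups. The step needs oxygen delivery to the aryl‑bound carbon, only once, and faster than the 3,3‑acyloxy shift: the σ‑withdrawing ester makes the distal alkyne carbon the electrophilic one, the oxygen atoms at C7 and O1 ortho to C8 stabilise positive charge at that same carbon, the N‑oxide is present in full from the start yet limited to a small excess, and the internal acyloxy trap is faster than a second intermolecular oxidation. The quaternary propargylic carbon offers no hydrogen for a 1,2‑hydride shift, both positions ortho to C8 are substituted so that hydroarylation of a reversibly formed allenyl ester to an indene is impossible, and the coumarin C3=C4 and senecioyl C=C bonds are too electron‑poor to trap the carbene.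

Compound list
1 | umbelliferone (7‑hydroxy‑2H‑chromen‑2‑one) | O=c1ccc2ccc(O)cc2o1 | starting material
2 | 7‑hydroxy‑8‑iodocoumarin | O=c1ccc2ccc(O)c(I)c2o1 | intermediate
3 | 8‑iodo‑7‑methoxycoumarin | COc1ccc2ccc(=O)oc2c1I | intermediate
4 | 2‑methylbut‑3‑yn‑2‑ol | CC(C)(O)C#C | starting material
5 | 3‑methylbut‑2‑enoyl chloride (senecioyl chloride) | CC(C)=CC(=O)Cl | starting material
6 | lithium 2‑methylbut‑3‑yn‑2‑olate | [Li+].[O-]C(C)(C)C#C | intermediate
7 | 2‑methylbut‑3‑yn‑2‑yl 3‑methylbut‑2‑enoate | C#CC(C)(C)OC(=O)C=C(C)C | intermediate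
8 | 4‑(7‑methoxy‑2‑oxo‑2H‑chromen‑8‑yl)‑2‑methylbut‑3‑yn‑2‑yl 3‑methylbut‑2‑enoate | COc1ccc2ccc(=O)oc2c1C#CC(C)(C)OC(=O)C=C(C)C | intermediate
9 | 8‑methylquinoline N‑oxide | Cc1cccc2ccc[n+]([O-])c12 | starting material
10 | kimcuongin | COc1ccc2ccc(=O)oc2c1C(=O)C(OC(=O)C=C(C)C)=C(C)C | target

Total step count: 5. Longest linear sequence: 4 steps (1 → 2 → 3 → 8 → 10); step 3 is a one‑step side branch.

Steps most likely to fail

Step 5. The gold‑promoted 3,3‑acyloxy shift, or ionisation of the aryl‑conjugated tertiary ester, may outrun the bimolecular oxygen transfer. The 7‑methoxy oxygen may also intercept the carbene, or a second oxygen transfer may take place. The fallback makes the enol ester from a 1,2‑diketone and involves no gold carbene. Setting out from 3, Sonogashira coupling with commercial 3‑methylbut‑1‑yne (PdCl2(PPh3)2, CuI, Et3N, THF, closed vessel) should give 7‑methoxy‑8‑(3‑methylbut‑1‑yn‑1‑yl)coumarin F1. Wacker‑type alkyne oxidation (PdBr2, CuBr2, O2, aqueous dioxane, 60 °C), which spares the coumarin C3=C4 bond, should give 1‑(7‑methoxy‑2‑oxo‑2H‑chromen‑8‑yl)‑3‑methylbutane‑1,2‑dione F2. The only enolisable position of F2 is the isopropyl C–H. LiHMDS in THF at −78 °C should convert it into lithium 1‑(7‑methoxy‑2‑oxo‑2H‑chromen‑8‑yl)‑3‑methyl‑1‑oxobut‑2‑en‑2‑olate F3. Acylation with 5 should occur on oxygen, because the enolate carbon is fully substituted, and returns to the route at 10.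

Step 4. Oxidative addition and transmetalation at the flanked C8 position may be slow, which leaves the alkyne open to oxidative homocoupling. The tertiary propargylic ester may also be lost through metal‑induced ionisation or elimination. The fallback couples first and esterifies afterwards. Setting out from 3, Sonogashira coupling with the free alcohol 4, a robust partner that carries no leaving group, should give 8‑(3‑hydroxy‑3‑methylbut‑1‑yn‑1‑yl)‑7‑methoxycoumarin F4. Deprotonation with LiHMDS, which is non‑nucleophilic towards the lactone, in THF at −78 °C should give lithium 4‑(7‑methoxy‑2‑oxo‑2H‑chromen‑8‑yl)‑2‑methylbut‑3‑yn‑2‑olate F5. Acylation of F5 with 5 rejoins the route at 8.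

Step 3. Acylation of the hindered alkoxide may be slow enough for it to act as a base, causing dehydrochlorination of the acid chloride and migration of the double bond out of conjugation. Material may also be lost by evaporation. The fallback forms the ester bond first and the alkene afterwards. Setting out from 4, carbodiimide coupling with diethylphosphonoacetic acid (DCC, CH2Cl2, rt) runs through a reactive ketene and therefore esterifies tertiary alcohols. It should give 2‑methylbut‑3‑yn‑2‑yl 2‑(diethoxyphosphoryl)acetate F6. NaH (1.0 equiv, THF, 0 °C) removes the more acidic P–CH2–C(=O) proton to give the sodium phosphonate carbanion of F6, sodium 1‑(diethoxyphosphoryl)‑2‑[(2‑methylbut‑3‑yn‑2‑yl)oxy]‑2‑oxoethan‑1‑ide F7. Horner–Wadsworth–Emmons olefination of F7 with acetone builds the C=CMe2 bond directly in conjugation and returns to the route at 7.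

Further compounds
F1 | step 5 | 7‑methoxy‑8‑(3‑methylbut‑1‑yn‑1‑yl)coumarin | COc1ccc2ccc(=O)oc2c1C#CC(C)C
F2 | step 5 | 1‑(7‑methoxy‑2‑oxo‑2H‑chromen‑8‑yl)‑3‑methylbutane‑1,2‑dione | COc1ccc2ccc(=O)oc2c1C(=O)C(=O)C(C)C
F3 | step 5 | lithium 1‑(7‑methoxy‑2‑oxo‑2H‑chromen‑8‑yl)‑3‑methyl‑1‑oxobut‑2‑en‑2‑olate | [Li+].COc1ccc2ccc(=O)oc2c1C(=O)C([O-])=C(C)C
F4 | step 4 | 8‑(3‑hydroxy‑3‑methylbut‑1‑yn‑1‑yl)‑7‑methoxycoumarin | COc1ccc2ccc(=O)oc2c1C#CC(C)(C)O
F5 | step 4 | lithium 4‑(7‑methoxy‑2‑oxo‑2H‑chromen‑8‑yl)‑2‑methylbut‑3‑yn‑2‑olate | [Li+].COc1ccc2ccc(=O)oc2c1C#CC(C)(C)[O-]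
F6 | step 3 | 2‑methylbut‑3‑yn‑2‑yl 2‑(diethoxyphosphoryl)acetate | C#CC(C)(C)OC(=O)CP(=O)(OCC)OCC
F7 | step 3 | sodium 1‑(diethoxyphosphoryl)‑2‑[(2‑methylbut‑3‑yn‑2‑yl)oxy]‑2‑oxoethan‑1‑ide | [Na+].C#CC(C)(C)OC(=O)[CH-]P(=O)(OCC)OCC
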